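## Retrosynthetic overview

1. Atom labels for the macrocycle: C1 (CH bearing isopropenyl), C2, C3=C4(CO2Me), C5, C6(=O), C7, C8(Me)(O), C9, C10(=O), C11(H)(O), C12, C13(=O), C14.
2. The oxolan-3-one ring is formed last, by transannular 5-exo oxa-Michael addition of the C8 hydroxyl to C11 of a 14-membered 2-ene-1,4-dione. The carbocycle is closed just before, in the same flask, by carbene-catalysed hydroacylation of a terminal ynone (C10–C11).
3. The open-chain ynone aldehyde comes from a Z-selective Horner–Wadsworth–Emmons olefination (C3=C4) of a C4–C10 keto phosphonate with a C1–C3/C11–C14 aldehyde.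
4. The keto phosphonate comes from a Stetter addition (C5–C6) of a C6–C10 aldehyde to a 2-phosphonoacrylate. That aldehyde comes from dimethyl 3-hydroxy-3-methylglutarate by esterase desymmetrisation, which sets C8.
5. The second aldehyde comes from a 4-isopropenyl δ-lactone (rhodium-catalysed asymmetric 1,4-addition, sets C1) opened by a silylacetylide. Ring order: carbocycle, then oxolanone (sets C11).

Assumption: the esterase is taken to give the (S)-half-ester and (R)-BINAP the (R)-lactone, as for closely related substrates; if either sense is reversed, the other carboxyl arm of the half-ester is reduced or (S)-BINAP is used.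

## Route

Step 1
Reactants: 1 dimethyl 3-hydroxy-3-methylpentanedioate
Product: 2 (3S)-3-hydroxy-5-methoxy-3-methyl-5-oxopentanoic acid
Conditions: pig liver esterase, phosphate buffer pH 8, 25 °C, pH-stat (1 M NaOH); then HCl to pH 2
Reagents that add atoms: water, O
Why: Enzymatic desymmetrisation (serine-esterase hydrolysis of one enantiotopic ester arm of the prochiral diester) makes the carbinol carbon, the later C8, stereogenic as S without any metal.

Step 2
Reactants: 2 (3S)-3-hydroxy-5-methoxy-3-methyl-5-oxopentanoic acid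
Product: 4 methyl (3S)-3-hydroxy-3-methyl-5-[(triethylsilyl)oxy]pentanoate, via methyl (3S)-3,5-dihydroxy-3-methylpentanoate 3 (not isolated)
Conditions: BH3·SMe2, THF, 0 °C → rt; MeOH; then Et3SiCl, imidazole, DMF, 0 °C
Reagents that add atoms: chlorotriethylsilane, CC[Si](Cl)(CC)CC
Why: Chemoselective borane reduction of the carboxylic acid beside the methyl ester, then silylation of the primary hydroxyl (the tertiary one is inert) before the hydroxy ester can lactonise; the stereocentre is not touched.

Step 3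
Reactants: 4 methyl (3S)-3-hydroxy-3-methyl-5-[(triethylsilyl)oxy]pentanoate
Product: 5 (3S)-3-hydroxy-3-methyl-5-[(triethylsilyl)oxy]pentanal
Conditions: i-Bu2AlH (2.2 equiv), CH2Cl2, −78 °C; MeOH, aq. KNaC4H4O6
Reagents that add atoms: none
Why: Partial ester reduction with i-Bu2AlH; the aluminium hemiacetal, chelated by the neighbouring tertiary alkoxide, survives at −78 °C and gives the aldehyde (C6) on work-up.

Step 4
Reactants: 6 methyl 2-[bis(2,2,2-trifluoroethoxy)phosphoryl]acetate; 7 paraformaldehyde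
Product: 8 methyl 2-[bis(2,2,2-trifluoroethoxy)phosphoryl]prop-2-enoate
Conditions: (CH2O)n, piperidine (cat.), AcOH (cat.), PhMe, reflux, Dean–Stark; used fresh
Reagents that add atoms: none
Why: Knoevenagel methylenation of the active-methylene phosphonoacetate in a non-nucleophilic medium that leaves the trifluoroethyl phosphonate esters intact.

Step 5
Reactants: 5 (3S)-3-hydroxy-3-methyl-5-[(triethylsilyl)oxy]pentanal; 8 methyl 2-[bis(2,2,2-trifluoroethoxy)phosphoryl]prop-2-enoate
Product: 9 methyl (6S)-2-[bis(2,2,2-trifluoroethoxy)phosphoryl]-6-hydroxy-6-methyl-4-oxo-8-[(triethylsilyl)oxy]octanoate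
Conditions: 3-benzyl-5-(2-hydroxyethyl)-4-methylthiazolium chloride (20 mol%), Et3N (20 mol%), 1,4-dioxane, 60 °C, slow addition of 8
Reagents that add atoms: none
Why: Intermolecular Stetter reaction (thiazolylidene umpolung of the aliphatic aldehyde, addition to the doubly activated terminal acceptor) forms C5–C6; the new centre at C2 is a mixture that is erased in step 9.

Step 6
Reactants: 10 5,6-dihydro-2H-pyran-2-one; 11 4,4,5,5-tetramethyl-2-(prop-1-en-2-yl)-1,3,2-dioxaborolane
Product: 12 (4R)-4-(prop-1-en-2-yl)oxan-2-one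
Conditions: [Rh(OH)(cod)]2 (2.5 mol%), (R)-BINAP (6 mol%), 1,4-dioxane/H2O 10:1, 50 °C
Reagents that add atoms: none
Why: Rhodium-catalysed asymmetric 1,4-addition of the alkenylboronate (Hayashi–Miyaura); the (R)-BINAP complex selects one face of the lactone enoate and sets C1 as R.

Step 7
Reactants: 12 (4R)-4-(prop-1-en-2-yl)oxan-2-one; 13 ethynyl(trimethyl)silane
Product: 14 (5R)-7-hydroxy-5-(prop-1-en-2-yl)-1-(trimethylsilyl)hept-1-yn-3-one
Conditions: 13, n-BuLi, THF, −78 °C; then 12, −78 °C; AcOH quench at −78 °C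
Reagents that add atoms: none
Why: Mono-addition of the lithium acetylide to the δ-lactone; the lithium hemiketal alkoxide is stable at −78 °C, so a second addition is blocked and the hydroxy ynone (C13 ketone) is released on protonation.

Step 8
Reactants: 14 (5R)-7-hydroxy-5-(prop-1-en-2-yl)-1-(trimethylsilyl)hept-1-yn-3-one
Product: 15 (3R)-5-oxo-3-(prop-1-en-2-yl)-7-(trimethylsilyl)hept-6-ynal
Conditions: Dess–Martin periodinane, CH2Cl2, 0 °C → rt
Reagents that add atoms: none
Why: Dess–Martin oxidation of the primary alcohol to the C3 aldehyde under neutral conditions that spare the silyl ynone and the alkene.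

Step 9
Reactants: 9 methyl (6S)-2-[bis(2,2,2-trifluoroethoxy)phosphoryl]-6-hydroxy-6-methyl-4-oxo-8-[(triethylsilyl)oxy]octanoate; 15 (3R)-5-oxo-3-(prop-1-en-2-yl)-7-(trimethylsilyl)hept-6-ynal
Product: 16 methyl (2Z,5R)-2-[(4S)-4-hydroxy-4-methyl-2-oxo-6-[(triethylsilyl)oxy]hexyl]-7-oxo-5-(prop-1-en-2-yl)-9-(trimethylsilyl)non-2-en-8-ynoate
Conditions: 9, KN(SiMe3)2 (1.0 equiv), 18-crown-6, THF, −78 °C; then 15, −78 → −40 °C
Reagents that add atoms: none
Why: Still–Gennari variant of the Horner–Wadsworth–Emmons olefination; the electron-poor phosphonate with a dissociated potassium counter-ion eliminates from the kinetic adduct and places C2 cis to CO2Me (Z), while one equivalent of base deprotonates only the phosphonate.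

Step 10
Reactants: 16 methyl (2Z,5R)-2-[(4S)-4-hydroxy-4-methyl-2-oxo-6-[(triethylsilyl)oxy]hexyl]-7-oxo-5-(prop-1-en-2-yl)-9-(trimethylsilyl)non-2-en-8-ynoate
Product: 17 methyl (2Z,5R)-2-[(4S)-4,6-dihydroxy-4-methyl-2-oxohexyl]-7-oxo-5-(prop-1-en-2-yl)non-2-en-8-ynoate
Conditions: Bu4NF (2.4 equiv), AcOH (2.4 equiv), THF, 0 °C
Reagents that add atoms: none
Why: Fluoride desilylation cleaves both the primary O–Si bond and the alkynyl C–Si bond; the acetic acid buffer suppresses retro-aldol and conjugate addition to the freed ynone.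

Step 11
Reactants: 17 methyl (2Z,5R)-2-[(4S)-4,6-dihydroxy-4-methyl-2-oxohexyl]-7-oxo-5-(prop-1-en-2-yl)non-2-en-8-ynoate
Product: 18 methyl (2Z,5R)-2-[(4S)-4-hydroxy-4-methyl-2,6-dioxohexyl]-7-oxo-5-(prop-1-en-2-yl)non-2-en-8-ynoate
Conditions: Dess–Martin periodinane, CH2Cl2, 0 °C; filtered cold, used at once
Reagents that add atoms: none
Why: Dess–Martin oxidation of the primary alcohol gives the C10 aldehyde without base, so the keto aldehyde is not exposed to aldol conditions; the tertiary hydroxyl is inert.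

Step 12
Reactants: 18 methyl (2Z,5R)-2-[(4S)-4-hydroxy-4-methyl-2,6-dioxohexyl]-7-oxo-5-(prop-1-en-2-yl)non-2-en-8-ynoate
Product: 20 methyl (1R,5Z,8R,12S)-1-methyl-3,10,13-trioxo-8-(prop-1-en-2-yl)-15-oxabicyclo[10.2.1]pentadec-5-ene-5-carboxylate, via macrocyclic ene-dione 19 (not isolated)
Conditions: 2-(pentafluorophenyl)-6,7-dihydro-5H-pyrrolo[2,1-c][1,2,4]triazol-2-ium tetrafluoroborate (30 mol%), i-Pr2NEt (30 mol%), PhMe, 40 °C, 18 added by syringe pump over 12 h (2 mM)
Reagents that add atoms: none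
Why: Proposed new method: a carbene-catalysed macrocyclising Stetter hydroacylation of a terminal ynone, in which the triazolylidene turns the C10 aldehyde into a Breslow intermediate that attacks the unhindered ynone β-carbon C11 (14-membered ring), proton transfer and loss of the carbene give the 2-ene-1,4-dione 19, and the C8 hydroxyl then adds 5-exo across the ring to C11 (transannular oxa-Michael), where only the cis-bridged oxolanone can span the ten-carbon bridge so C11 is set as S from C8; the closest known reactions are intramolecular Stetter reactions forming five- and six-membered rings, carbene-catalysed hydroacylation of activated alkynes, acyl-radical macrocyclisations onto Michael acceptors, and the ene-dione/oxa-Michael closure seen after furan oxidation.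

## Compound list

1 | dimethyl 3-hydroxy-3-methylpentanedioate | COC(=O)CC(C)(O)CC(=O)OC | starting material
2 | (3S)-3-hydroxy-5-methoxy-3-methyl-5-oxopentanoic acid | COC(=O)C[C@@](C)(O)CC(=O)O | intermediate
3 | methyl (3S)-3,5-dihydroxy-3-methylpentanoate | COC(=O)C[C@@](C)(O)CCO | intermediate
4 | methyl (3S)-3-hydroxy-3-methyl-5-[(triethylsilyl)oxy]pentanoate | COC(=O)C[C@@](C)(O)CCO[Si](CC)(CC)CC | intermediate
5 | (3S)-3-hydroxy-3-methyl-5-[(triethylsilyl)oxy]pentanal | O=CC[C@@](C)(O)CCO[Si](CC)(CC)CC | intermediate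
6 | methyl 2-[bis(2,2,2-trifluoroethoxy)phosphoryl]acetate | COC(=O)CP(=O)(OCC(F)(F)F)OCC(F)(F)F | starting material
7 | paraformaldehyde (drawn as formaldehyde) | C=O | starting material
8 | methyl 2-[bis(2,2,2-trifluoroethoxy)phosphoryl]prop-2-enoate | COC(=O)C(=C)P(=O)(OCC(F)(F)F)OCC(F)(F)F | intermediate
9 | methyl (6S)-2-[bis(2,2,2-trifluoroethoxy)phosphoryl]-6-hydroxy-6-methyl-4-oxo-8-[(triethylsilyl)oxy]octanoate (both C2 epimers) | COC(=O)C(CC(=O)C[C@@](C)(O)CCO[Si](CC)(CC)CC)P(=O)(OCC(F)(F)F)OCC(F)(F)F | intermediate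
10 | 5,6-dihydro-2H-pyran-2-one | O=C1C=CCCO1 | starting material
11 | 4,4,5,5-tetramethyl-2-(prop-1-en-2-yl)-1,3,2-dioxaborolane | CC(=C)B1OC(C)(C)C(C)(C)O1 | starting material
12 | (4R)-4-(prop-1-en-2-yl)oxan-2-one | C=C(C)[C@H]1CC(=O)OCC1 | intermediate
13 | ethynyl(trimethyl)silane | C#C[Si](C)(C)C | starting material
14 | (5R)-7-hydroxy-5-(prop-1-en-2-yl)-1-(trimethylsilyl)hept-1-yn-3-one | C=C(C)[C@H](CCO)CC(=O)C#C[Si](C)(C)C | intermediate
15 | (3R)-5-oxo-3-(prop-1-en-2-yl)-7-(trimethylsilyl)hept-6-ynal | C=C(C)[C@H](CC=O)CC(=O)C#C[Si](C)(C)C | intermediate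
16 | methyl (2Z,5R)-2-[(4S)-4-hydroxy-4-methyl-2-oxo-6-[(triethylsilyl)oxy]hexyl]-7-oxo-5-(prop-1-en-2-yl)-9-(trimethylsilyl)non-2-en-8-ynoate | C=C(C)[C@H](C/C=C(\C(=O)OC)CC(=O)C[C@@](C)(O)CCO[Si](CC)(CC)CC)CC(=O)C#C[Si](C)(C)C | intermediate
17 | methyl (2Z,5R)-2-[(4S)-4,6-dihydroxy-4-methyl-2-oxohexyl]-7-oxo-5-(prop-1-en-2-yl)non-2-en-8-ynoate | C=C(C)[C@H](C/C=C(\C(=O)OC)CC(=O)C[C@@](C)(O)CCO)CC(=O)C#C | intermediate
18 | methyl (2Z,5R)-2-[(4S)-4-hydroxy-4-methyl-2,6-dioxohexyl]-7-oxo-5-(prop-1-en-2-yl)non-2-en-8-ynoate | C=C(C)[C@H](C/C=C(\C(=O)OC)CC(=O)C[C@@](C)(O)CC=O)CC(=O)C#C | intermediate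
19 | methyl (1Z,4R,7E,11R)-11-hydroxy-11-methyl-6,9,13-trioxo-4-(prop-1-en-2-yl)cyclotetradeca-1,7-diene-1-carboxylate | C=C(C)[C@@H]1C/C=C(\C(=O)OC)CC(=O)C[C@@](C)(O)CC(=O)/C=C/C(=O)C1 | intermediate
20 | methyl (1R,5Z,8R,12S)-1-methyl-3,10,13-trioxo-8-(prop-1-en-2-yl)-15-oxabicyclo[10.2.1]pentadec-5-ene-5-carboxylate | C=C(C)[C@@H]1C/C=C(\C(=O)OC)CC(=O)C[C@]2(C)CC(=O)[C@H](CC(=O)C1)O2 | target

## Step count and risks

Total steps: 12. Longest linear sequence: 8 (steps 1, 2, 3, 5, 9, 10, 11, 12; from 1 to 20).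

The three steps most likely to fail:

**Step 12 (the new macrocyclisation).** The carbene may be consumed by the ynone, or the base-sensitive keto aldehyde 18 may undergo aldol chemistry before the slow ring closure. The fallback makes the same C10–C11 bond by known nickel chemistry and sets out from 18. A zerovalent-nickel-catalysed reductive aldehyde–alkyne macrocyclisation (Ni(cod)2, 1,3-dimesitylimidazol-2-ylidene, Et3SiH, THF, high dilution) gives methyl (1Z,4R,7E,11S)-11-hydroxy-11-methyl-6,13-dioxo-4-(prop-1-en-2-yl)-9-[(triethylsilyl)oxy]cyclotetradeca-1,7-diene-1-carboxylate F1 as a mixture at the silyloxy carbon. HF·pyridine then frees methyl (1Z,4R,7E,11S)-9,11-dihydroxy-11-methyl-6,13-dioxo-4-(prop-1-en-2-yl)cyclotetradeca-1,7-diene-1-carboxylate F2. Dess–Martin oxidation of the allylic alcohol comes back to the route at ene-dione 19, which closes to 20 as before. If the tertiary hydroxyl has already added to the enone at the F1 or F2 stage, the same oxidation still gives 20.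

**Step 5 (Stetter addition to the phosphonoacrylate).** Acceptor 8 may oligomerise under amine and carbene, or the β-hydroxy aldehyde may degrade. The fallback switches from polar umpolung to a radical hydroacylation and sets out from 5 with 8. Irradiation at 365 nm with (n-Bu4N)4[W10O32] (2 mol%) in MeCN at rt abstracts the aldehyde hydrogen, and the acyl radical adds to 8 in a Giese reaction. This comes back to the route directly at 9 and makes no new compound (F0).

**Step 2 (reduction and silylation in one pot).** The hydroxy ester 3 may close to the lactone faster than it is silylated. The fallback accepts the lactone and sets out from 2. BH3·SMe2 followed by acid gives (4S)-4-hydroxy-4-methyloxan-2-one F3. Me3Al with MeNH(OMe)·HCl opens it to (3S)-3,5-dihydroxy-N-methoxy-N,3-dimethylpentanamide F4. Et3SiCl and imidazole give (3S)-3-hydroxy-N-methoxy-N,3-dimethyl-5-[(triethylsilyl)oxy]pentanamide F5. i-Bu2AlH at −78 °C reduces the amide to the aldehyde and comes back to the route at 5, so step 3 is not needed.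

Further compounds
F1 | step 12 | methyl (1Z,4R,7E,11S)-11-hydroxy-11-methyl-6,13-dioxo-4-(prop-1-en-2-yl)-9-[(triethylsilyl)oxy]cyclotetradeca-1,7-diene-1-carboxylate (both C9 epimers) | C=C(C)[C@@H]1C/C=C(\C(=O)OC)CC(=O)C[C@@](C)(O)CC(O[Si](CC)(CC)CC)/C=C/C(=O)C1
F2 | step 12 | methyl (1Z,4R,7E,11S)-9,11-dihydroxy-11-methyl-6,13-dioxo-4-(prop-1-en-2-yl)cyclotetradeca-1,7-diene-1-carboxylate (both C9 epimers) | C=C(C)[C@@H]1C/C=C(\C(=O)OC)CC(=O)C[C@@](C)(O)CC(O)/C=C/C(=O)C1
F0 | step 5 | none | none
F3 | step 2 | (4S)-4-hydroxy-4-methyloxan-2-one | O=C1C[C@@](C)(O)CCO1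
F4 | step 2 | (3S)-3,5-dihydroxy-N-methoxy-N,3-dimethylpentanamide | CON(C)C(=O)C[C@@](C)(O)CCO
F5 | step 2 | (3S)-3-hydroxy-N-methoxy-N,3-dimethyl-5-[(triethylsilyl)oxy]pentanamide | CON(C)C(=O)C[C@@](C)(O)CCO[Si](CC)(CC)CC
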